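The readings were computed for an exercise, noise included.

Between 8.00 d and 15.0 d the epsilon run falls from 48.8% to 27.3% of target while its starting material reads 0% and 0.3%, so a later step, an over-reaction, is consuming target, and the set-ups below are judged by the target that stands at the end or at the outlet.

| setting | epsilon | gamma | theta | alder | ash | birch | larch |
|---|---|---|---|---|---|---|---|
| starting material | 0.050 M | 0.050 M | 0.050 M | 0.050 M | 0.050 M (fed, over 12.5 d) | 0.050 M | 0.050 M |
| second substrate | 0.10 M | 0.14 M | 0.22 M | 0.100 M | 0.100 M | 0.100 M | 0.100 M |
| enzyme | 5 µM | 5 µM | 5 µM | 5.0 µM | 5.0 µM | 5.0 µM | 5.0 µM |
| remark | run made earlier | run made earlier | run made earlier | a tube with plug flow, the mixed feed as stated, residence time 25 d | all but starting material at the start; starting material goes in evenly over 12.5 d, the run ends at 25 d | everything together in a closed stirred flask, run for 25 d | one stirred flow tank at steady state, fed with the mixture as stated, mean residence time 25 d |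
| time |  |  |  | 25 d | 25 d | 25 d |  |

| run | time / d | target / % | starting material / % |
|---|---|---|---|
| epsilon | 1.25 | 32.6 | 66.5 |
| epsilon | 2.50 | 61.1 | 35.3 |
| epsilon | 4.00 | 76.4 | 8.5 |
| epsilon | 8.00 | 48.8 | 0 |
| epsilon | 15.0 | 27.3 | 0.3 |
| gamma | 2.50 | 61.5 | 32.1 |
| gamma | 8.00 | 26.7 | 0 |
| gamma | 15.0 | 5.4 | 0.2 |
| gamma | 20.0 | 1.6 | 0.9 |
| gamma | 30.0 | 0 | 0 |
| theta | 2.50 | 62.3 | 29.6 |
| theta | 8.00 | 5.2 | 0.7 |
| theta | 15.0 | 0 | 0.8 |
| theta | 20.0 | 0 | 0 |
| theta | 30.0 | 0.2 | 0.1 |

(readings scatter by 0.5 percentage points)

- the stated concentrations are those of everything mixed, before any reaction; amounts are the same in each set-up
- the numbers in the tables scatter with a standard deviation of 0.5 percentage points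
- the feed brings no volume worth counting
- the earlier runs were made in a closed, stirred flask

1. the set-up with the highest amount of target at the outlet or at the end, in percent of the starting material put in ("none" if the first two lie within 2 percentage points) (alder / ash / birch / larch / none)
2. amount of target at the outlet or at the end, in percent of the starting material put in, alder
3. amount of target at the outlet or at the end, in percent of the starting material put in, ash
4. amount of target at the outlet or at the end, in percent of the starting material put in, birch
5. amount of target at the outlet or at the end, in percent of the starting material put in, larch

Take the loss of target as first order in target and in second substrate, each event using one more second substrate. Epsilon charges twice as much second substrate as starting material, so once starting material has reacted, second substrate left equals target left, and the reciprocal of the target concentration rises straight with time. Its slope between those readings is the over-reaction constant 4.61 /M/d, the target lost per day per unit of target and of second substrate. Gamma gives a second reading from another charge: over the same stretch the same balance puts its second substrate at 0.0534 M and then 0.0427 M, so the decay there can be treated as roughly pseudo-first-order, and replacing that second-substrate curve by the mean of its two ends gives 4.75 /M/d.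

Birch has epsilon's charge and vessel, so my reckoning continues the straight line from the last epsilon reading to 16.8% at 25 d, and alder takes the same value, since each slice of plug flow is a closed flask of the same age. Ash, reckoned as if its whole charge stood as target at 12.5 d, comes by the same line to 25.8%, a figure that counts no loss of target during the feed. Larch takes in its charge at 0.0400 /d, against the 0.259 /d at which epsilon consumed its own charge over the first 2.50 d, so I assume, as a working estimate, that larch's starting material has reacted. Its target then satisfies: charge less target equals constant times residence time times target squared. That gives 33.9%, with second substrate reckoned at 0.0169 M against 0.100 M charged, and this puts larch first.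

The forecast gave 16.8% for alder, 20% for ash, 16.8% for birch and 34% for larch, naming larch best, on this ground: “The stirred tank holds second substrate low at steady state”. The flask gives 16.4% for alder, 19.8% for ash, 16.4% for birch and 31.8% for larch, so larch leads.

    starting material + enzyme ⇌ starting complex (K = 21.9 /M, k = 71600 /M/h)
    second substrate + starting complex ⇌ ternary complex (K = 280 /M, k = 70600 /M/h)
    ternary complex → enzyme + target (k = 133 /h)
    second substrate + enzyme + target → enzyme + over-reaction product (k = 39700 /M²/h)

In alder the over-reaction step, with the other concentrations as charged, gives target a half-life of 1.5 d, shorter than the 25 d of residence. Continued from the last epsilon reading with the carried constant, the straight line puts birch at 1.73% at 250 d, and the flask gives 1.67%.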